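Which way does the substrate go in these runs? Down, and at a steady pace, so the easy first step is to lay a ruler along its readings.

the same everywhere: substrate 0.50 M; gas 25 mM (held)
- violet: second reagent 0.17 M; third reagent 2 M; capture agent 0.050 M; temperature 118 °C; run made earlier
- blue: second reagent 0.70 M; third reagent 2 M; capture agent 0.050 M; temperature 134 °C; run made earlier
- spring: second reagent 0.350 M; third reagent 2.00 M; capture agent 0.0500 M; at 110 °C until 80 s, from then on at 140 °C; time 2.0 min
- summer: second reagent 0.350 M; third reagent 2.00 M; capture agent 0.0500 M; temperature 110 °C; time 2.0 min
- midnight: second reagent 0.350 M; third reagent 2.00 M; capture agent 0.0500 M; temperature 140 °C; time 2.0 min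

- violet (time / s: target / %, substrate / %): 10.0: 0, 94.7; 12.0: 0, 93.3; 20.0: 0.3, 88.6; 30.0: 0.1, 82.7; 40.0: 0.5, 76.8; 60.0: 1.8, 66.2; 80.0: 3.0, 55.6
- blue (time / s: target / %, substrate / %): 10.0: 0, 91.7; 15.0: 0.9, 86.8; 25.0: 3.4, 78.6

(each reading ± 0.3 percentage points)

* the best flask by amount of target, in percent of the substrate charged; "all alike" if 1.5 percentage points covers them all (spring / summer / midnight / all alike)
* amount of target at the end, in percent of the substrate charged, spring
* amount of target at the end, in percent of the substrate charged, summer
* amount of target at the end, in percent of the substrate charged, midnight

What does the ruler give? I name the clearing time: the time the whole substrate charge takes at the straight-line speed of a run. In the violet run the substrate falls from 94.7% to 55.6% in 70.0 s, so 179 s. In the blue run the same ruler gives 115 s.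

But the blue run holds more second reagent as well as more heat, so why give the difference to temperature? Write the balance of the second reagent in the violet run, where it is charged below the substrate. By the last reading 44.4% of the substrate is gone, which is 0.222 M, more than the 0.17 M of second reagent charged, and the line is still straight. So the substrate does not pay one for one with second reagent, and I treat its loss as zero order and dependent on temperature. That is my judgement, not a proof.

And at the asked temperatures? I draw the logarithm of the clearing time straight through the two runs. That gives 224 s at 110 °C and 96.8 s at 140 °C, both outside the measured range.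

What does that say of target? It gives a ceiling, not a yield, since target comes from lost substrate. Summer loses 53.6% and spring 77.0%, while midnight's clearing time is shorter than its 2.0 min. My order is midnight, spring, summer, and I commit to no target values.

The forecast names midnight as best, with 16% for spring, 7% for summer and 24% for midnight. It reads the substrate line as “roughly zero order with a low apparent temperature dependence”.

The flasks give 28.4% in spring, 5.00% in summer and 49.6% in midnight, so midnight is best, and the forecast's midnight figure is 26 percentage points low.

    substrate + coupling partner → intermediate A (k = 0.316 M⁻¹ s⁻¹, Ea = 74.0 kJ mol⁻¹)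
    second reagent + intermediate A → intermediate B (k = 0.0253 M⁻¹ s⁻¹, Ea = 81.0 kJ mol⁻¹)
    third reagent + intermediate B → target (k = 0.00426 M⁻¹ s⁻¹, Ea = 85.0 kJ mol⁻¹)
    gas ⇌ coupling partner, rate k4*(csat - [coupling partner]) (kL = 0.272 s⁻¹)
    intermediate B + capture agent → trapped intermediate (k = 0.0286 M⁻¹ s⁻¹, Ea = 54.0 kJ mol⁻¹)
    substrate → decomposition product (k = 3.09 × 10⁻⁶ s⁻¹, Ea = 128 kJ mol⁻¹)
    (constants at 110 °C)

In summer the clearing time promised 53.6% of the substrate gone at 2.00 min, and the flask has lost 47.7%, a little behind the line. The neighbouring flask is summer itself, read at 50 s. The same clearing time gives 22.3% gone, so 77.7% left, and that flask holds 78.0% of substrate. Counted in percent of the substrate charged, that flask holds 17.9% as intermediate A, 3.44% as intermediate B and 0.517% as target.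

All runs are simulated for substances that don't exist.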